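## Retrosynthetic overview

1. Target 11 ⇐ bis-silyl ether 10 by cleaving the two ring-B silyl ethers.
2. Ring C is the only ring built (rings A and B are bought) and is closed last through the C3–C4 bond: an intramolecular crossed benzoin of racemic dialdehyde 9. The ring-A aldehyde carbon reacts as an acyl anion (Breslow intermediate of a chiral triazolylidene) on the C3 aldehyde, with dynamic kinetic resolution of the labile C2 centre, so C2 and C3 are both set in this step.
3. 9 ⇐ diol 8 ⇐ aldehyde–ester 7 ⇐ O-alkylation of salicylaldehyde 3 with racemic α-bromo ester 6 (O1–C2 bond).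
4. 3 ⇐ 2,4-dihydroxybenzaldehyde 1 + geranyl bromide 2; 6 ⇐ methyl 3,4-dihydroxyphenylacetate 4 via bis-silyl ether 5.

Assumption: the aminoindanol-derived triazolium catalyst is taken to be the antipode that gives the 3R carbinol; both mirror images of the catalyst are commercial.

## Route

Step 1
Reactants: 1 2,4-dihydroxybenzaldehyde; 2 geranyl bromide [(2E)-1-bromo-3,7-dimethylocta-2,6-diene]
Product: 3 4-{[(2E)-3,7-dimethylocta-2,6-dien-1-yl]oxy}-2-hydroxybenzaldehyde
Conditions: CsHCO3 (1.3 equiv), MeCN, 60 °C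
Reagents that add atoms: none
Why: Williamson ether synthesis (SN2) in which the mild hydrogencarbonate base alkylates only the more acidic 4-OH, the 2-OH being held in a hydrogen bond to the formyl group.

Step 2
Reactants: 4 methyl 2-(3,4-dihydroxyphenyl)acetate
Product: 5 methyl 2-[3,4-bis(tert-butyldimethylsilyloxy)phenyl]acetate
Conditions: tert-butyldimethylsilyl chloride (2.4 equiv), imidazole (5 equiv), DMF, rt
Reagents that add atoms: tert-butyldimethylsilyl chloride (TBSCl), CC(C)(C)[Si](C)(C)Cl
Why: Imidazole-promoted silylation of both catechol hydroxyls gives a protecting group that survives base, hydride and oxidant and can later be removed without touching the geranyl ether.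

Step 3
Reactants: 5 methyl 2-[3,4-bis(tert-butyldimethylsilyloxy)phenyl]acetate
Product: 6 methyl 2-bromo-2-[3,4-bis(tert-butyldimethylsilyloxy)phenyl]acetate (racemic)
Conditions: N-bromosuccinimide (1.05 equiv), azobisisobutyronitrile (5 mol %), PhCF3, 80 °C
Reagents that add atoms: N-bromosuccinimide (NBS), O=C1CCC(=O)N1Br
Why: Wohl–Ziegler radical bromination at the one C–H that is both benzylic and α to the ester; the racemic product is acceptable because C2 is set later.

Step 4
Reactants: 3 4-(geranyloxy)-2-hydroxybenzaldehyde; 6 racemic α-bromo ester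
Product: 7 methyl 2-[3,4-bis(tert-butyldimethylsilyloxy)phenyl]-2-(5-{[(2E)-3,7-dimethylocta-2,6-dien-1-yl]oxy}-2-formylphenoxy)acetate (racemic)
Conditions: K2CO3 (1.5 equiv), acetone, rt
Reagents that add atoms: none
Why: Williamson O-alkylation of the salicylaldehyde phenoxide by the activated benzylic α-bromo ester (the same coupling that opens classical 2-arylbenzofuran syntheses) forms the O1–C2 bond, and anhydrous carbonate in acetone at rt leaves the aryl silyl ethers intact.

Step 5
Reactants: 7 racemic aldehyde–ester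
Product: 8 2-[3,4-bis(tert-butyldimethylsilyloxy)phenyl]-2-[5-(geranyloxy)-2-(hydroxymethyl)phenoxy]ethan-1-ol (racemic)
Conditions: LiBH4 (2.5 equiv), THF, 0 °C → rt; pH 7 buffer work-up
Reagents that add atoms: none
Why: Borohydride reduction takes the ester and the aryl aldehyde together to the diol, avoiding an unworkable ester-over-aldehyde differentiation, and leaves alkenes, aryl ethers and silyl ethers untouched.

Step 6
Reactants: 8 racemic diol
Product: 9 2-{1-[3,4-bis(tert-butyldimethylsilyloxy)phenyl]-2-oxoethoxy}-4-(geranyloxy)benzaldehyde (racemic dialdehyde, used at once)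
Conditions: Dess–Martin periodinane (2.6 equiv), pyridine (6 equiv), CH2Cl2, 0 °C → rt
Reagents that add atoms: none
Why: Pyridine-buffered Dess–Martin oxidation converts both primary alcohols to aldehydes without over-oxidation and without acid that would ionise the electron-rich benzylic alcohol or attack the geranyl alkenes.

Step 7
Reactants: 9 racemic dialdehyde
Product: 10 (2R,3R)-2-[3,4-bis(tert-butyldimethylsilyloxy)phenyl]-7-(geranyloxy)-3-hydroxychroman-4-one
Conditions: cis-5a,10b-dihydro-2-(pentafluorophenyl)-4H,6H-indeno[2,1-b][1,2,4]triazolo[4,3-d][1,4]oxazinium tetrafluoroborate (15 mol %, antipode chosen for the 3R configuration of 10), Et3N (1.0 equiv), toluene, 23 °C, under argon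
Reagents that add atoms: none
Why: Proposed new method: the triazolylidene forms its Breslow intermediate at the aryl aldehyde (the α-branched aryloxy aldehyde is too hindered to be a good donor but is the more electrophilic acceptor), and this acyl anion equivalent at C4 attacks the C3 aldehyde in a 6-exo intramolecular crossed benzoin while Et3N racemises the α-aryl-α-aryloxy aldehyde through its enol, so the catalyst fixes the 3R carbinol and consumes only the enantiomer that can place the C2 aryl group equatorial and trans to the new OH (2R), the conjugated aryl ketone also being the thermodynamic regioisomer; the closest known reactions are the enantioselective NHC-catalysed intramolecular aldehyde–ketone crossed benzoin to 3-hydroxychroman-4-ones and dynamic kinetic resolutions in NHC-catalysed cross-benzoin additions.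

Step 8
Reactants: 10 (2R,3R) bis-silyl ether
Product: 11 (2R,3R)-2-(3,4-dihydroxyphenyl)-7-{[(2E)-3,7-dimethylocta-2,6-dien-1-yl]oxy}-3-hydroxychroman-4-one (target)
Conditions: HF·pyridine, pyridine, THF, 0 °C → rt
Reagents that add atoms: none
Why: Fluoride-driven cleavage of the two aryl silyl ethers (Si–F bond formation) under buffered, slightly acidic conditions neither enolises C3 nor opens ring C and leaves the allylic geranyl ether intact, so no stereocentre is touched.

## Compound list

1 | 2,4-dihydroxybenzaldehyde | O=Cc1ccc(O)cc1O | starting material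
2 | geranyl bromide, (2E)-1-bromo-3,7-dimethylocta-2,6-diene | CC(C)=CCC/C(C)=C/CBr | starting material
3 | 4-{[(2E)-3,7-dimethylocta-2,6-dien-1-yl]oxy}-2-hydroxybenzaldehyde | CC(C)=CCC/C(C)=C/COc1ccc(C=O)c(O)c1 | intermediate
4 | methyl 2-(3,4-dihydroxyphenyl)acetate | COC(=O)Cc1ccc(O)c(O)c1 | starting material
5 | methyl 2-[3,4-bis(tert-butyldimethylsilyloxy)phenyl]acetate | COC(=O)Cc1ccc(O[Si](C)(C)C(C)(C)C)c(O[Si](C)(C)C(C)(C)C)c1 | intermediate
6 | methyl 2-bromo-2-[3,4-bis(tert-butyldimethylsilyloxy)phenyl]acetate, racemic | COC(=O)C(Br)c1ccc(O[Si](C)(C)C(C)(C)C)c(O[Si](C)(C)C(C)(C)C)c1 | intermediate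
7 | methyl 2-[3,4-bis(tert-butyldimethylsilyloxy)phenyl]-2-[5-(geranyloxy)-2-formylphenoxy]acetate, racemic | CC(C)=CCC/C(C)=C/COc1ccc(C=O)c(OC(C(=O)OC)c2ccc(O[Si](C)(C)C(C)(C)C)c(O[Si](C)(C)C(C)(C)C)c2)c1 | intermediate
8 | 2-[3,4-bis(tert-butyldimethylsilyloxy)phenyl]-2-[5-(geranyloxy)-2-(hydroxymethyl)phenoxy]ethan-1-ol, racemic | CC(C)=CCC/C(C)=C/COc1ccc(CO)c(OC(CO)c2ccc(O[Si](C)(C)C(C)(C)C)c(O[Si](C)(C)C(C)(C)C)c2)c1 | intermediate
9 | 2-{1-[3,4-bis(tert-butyldimethylsilyloxy)phenyl]-2-oxoethoxy}-4-(geranyloxy)benzaldehyde, racemic | CC(C)=CCC/C(C)=C/COc1ccc(C=O)c(OC(C=O)c2ccc(O[Si](C)(C)C(C)(C)C)c(O[Si](C)(C)C(C)(C)C)c2)c1 | intermediate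
10 | (2R,3R)-2-[3,4-bis(tert-butyldimethylsilyloxy)phenyl]-7-(geranyloxy)-3-hydroxychroman-4-one | CC(C)=CCC/C(C)=C/COc1ccc2c(c1)O[C@H](c1ccc(O[Si](C)(C)C(C)(C)C)c(O[Si](C)(C)C(C)(C)C)c1)[C@@H](O)C2=O | intermediate
11 | (2R,3R)-2-(3,4-dihydroxyphenyl)-7-{[(2E)-3,7-dimethylocta-2,6-dien-1-yl]oxy}-3-hydroxychroman-4-one | CC(C)=CCC/C(C)=C/COc1ccc2c(c1)O[C@H](c1ccc(O)c(O)c1)[C@@H](O)C2=O | target

## Step count, longest sequence, risks and fallbacks

Total: 8 steps. Longest linear sequence: 7 steps (4 → 5 → 6 → 7 → 8 → 9 → 10 → 11); the ring-A branch (1 + 2 → 3) adds one step.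

**Step 7 (highest risk).** The catalyst may instead add to the aliphatic aldehyde, whose Breslow intermediate can expel the ring-A aryloxide or give the regioisomeric ketol, and racemisation of 9 may be too slow for a clean dynamic resolution. The fallback sets C2 beforehand and closes ring C through a ketyl instead of a Breslow intermediate; it sets out from 5 and 3 and comes back at 10. The potassium enolate of 5 (KN(SiMe3)2, THF, −78 °C) is hydroxylated with the antipode of (camphorylsulfonyl)oxaziridine that gives the S alcohol, methyl (2S)-2-[3,4-bis(tert-butyldimethylsilyloxy)phenyl]-2-hydroxyacetate F1. Mitsunobu coupling of F1 with 3 (PPh3, diisopropyl azodicarboxylate, toluene, 0 °C) inverts the centre and gives methyl (2R)-2-[3,4-bis(tert-butyldimethylsilyloxy)phenyl]-2-[5-(geranyloxy)-2-formylphenoxy]acetate F2. LiBH4 in THF gives (2R)-2-[3,4-bis(tert-butyldimethylsilyloxy)phenyl]-2-[5-(geranyloxy)-2-(hydroxymethyl)phenoxy]ethan-1-ol F3, and buffered Dess–Martin oxidation gives 2-{(1R)-1-[3,4-bis(tert-butyldimethylsilyloxy)phenyl]-2-oxoethoxy}-4-(geranyloxy)benzaldehyde F4. F4 is added at once to SmI2 (2.2 equiv) in THF/t-BuOH at −78 °C; the ketyl radical anion of the aryl aldehyde adds to the neighbouring aldehyde under non-basic conditions that do not epimerise C2, giving mainly (2R,3S,4S)-2-[3,4-bis(tert-butyldimethylsilyloxy)phenyl]-7-(geranyloxy)chromane-3,4-diol F5 (2,3-trans, 3,4-cis). MnO2 in CH2Cl2 oxidises only the benzylic C4 alcohol and gives 10; brief treatment with Et3N equilibrates any 2,3-cis isomer to trans.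

**Step 4.** The phenoxide may strip an aryl silyl ether, the electron-rich bromide may ionise, or 7 may undergo intramolecular aldol closure onto the formyl group. The fallback makes the O1–C2 bond under neutral conditions; it sets out from 5 and 3 and comes back at 7. The potassium enolate of 5 (KN(SiMe3)2, THF, −78 °C) is hydroxylated with 2-(phenylsulfonyl)-3-phenyloxaziridine to racemic methyl 2-[3,4-bis(tert-butyldimethylsilyloxy)phenyl]-2-hydroxyacetate F6. F6 is coupled with 3 under Mitsunobu conditions (PPh3, diisopropyl azodicarboxylate, toluene, 0 °C → rt) to give 7; any loss of configuration is irrelevant here.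

**Step 3.** N-Bromosuccinimide may brominate the electron-rich ring, and 6 is a labile benzylic bromide. The fallback avoids the bromide altogether; it sets out from 5 and 3 and comes back at 7. Diazo transfer to 5 (4-acetamidobenzenesulfonyl azide, 1,8-diazabicyclo[5.4.0]undec-7-ene, MeCN, rt) gives methyl 2-[3,4-bis(tert-butyldimethylsilyloxy)phenyl]-2-diazoacetate F7. Slow addition of F7 to 3 and Rh2(OAc)4 (1 mol %) in CH2Cl2 inserts the rhodium carbenoid into the phenolic O–H bond and gives 7 directly; slow addition and low temperature limit trapping of the intermediate by the formyl group.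

## Further compounds

F1 | step 7 | methyl (2S)-2-[3,4-bis(tert-butyldimethylsilyloxy)phenyl]-2-hydroxyacetate | COC(=O)[C@@H](O)c1ccc(O[Si](C)(C)C(C)(C)C)c(O[Si](C)(C)C(C)(C)C)c1
F2 | step 7 | methyl (2R)-2-[3,4-bis(tert-butyldimethylsilyloxy)phenyl]-2-[5-(geranyloxy)-2-formylphenoxy]acetate | CC(C)=CCC/C(C)=C/COc1ccc(C=O)c(O[C@@H](C(=O)OC)c2ccc(O[Si](C)(C)C(C)(C)C)c(O[Si](C)(C)C(C)(C)C)c2)c1
F3 | step 7 | (2R)-2-[3,4-bis(tert-butyldimethylsilyloxy)phenyl]-2-[5-(geranyloxy)-2-(hydroxymethyl)phenoxy]ethan-1-ol | CC(C)=CCC/C(C)=C/COc1ccc(CO)c(O[C@@H](CO)c2ccc(O[Si](C)(C)C(C)(C)C)c(O[Si](C)(C)C(C)(C)C)c2)c1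
F4 | step 7 | 2-{(1R)-1-[3,4-bis(tert-butyldimethylsilyloxy)phenyl]-2-oxoethoxy}-4-(geranyloxy)benzaldehyde | CC(C)=CCC/C(C)=C/COc1ccc(C=O)c(O[C@@H](C=O)c2ccc(O[Si](C)(C)C(C)(C)C)c(O[Si](C)(C)C(C)(C)C)c2)c1
F5 | step 7 | (2R,3S,4S)-2-[3,4-bis(tert-butyldimethylsilyloxy)phenyl]-7-(geranyloxy)chromane-3,4-diol | CC(C)=CCC/C(C)=C/COc1ccc2c(c1)O[C@H](c1ccc(O[Si](C)(C)C(C)(C)C)c(O[Si](C)(C)C(C)(C)C)c1)[C@@H](O)[C@H]2O
F6 | step 4 | methyl 2-[3,4-bis(tert-butyldimethylsilyloxy)phenyl]-2-hydroxyacetate, racemic | COC(=O)C(O)c1ccc(O[Si](C)(C)C(C)(C)C)c(O[Si](C)(C)C(C)(C)C)c1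
F7 | step 3 | methyl 2-[3,4-bis(tert-butyldimethylsilyloxy)phenyl]-2-diazoacetate | COC(=O)C(=[N+]=[N-])c1ccc(O[Si](C)(C)C(C)(C)C)c(O[Si](C)(C)C(C)(C)C)c1
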